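**Plan**
- Retrosynthetic cuts, in order: (i) the carboxyl group and the 5-OH are tied back as a six-membered aryl lactone (temporary ring); (ii) O1–C2 of the pyranone (oxa-Michael), then C3–C4 (aryl aldehyde + but-2-yne); (iii) prenyl → allyl → O-allyl ether (cross-metathesis, Claisen); (iv) the formyl carbon from the arene; (v) the benzylic C–aryl bond (phenol + enal).
- Forward order: the benzene ring is bought (3,5-dimethoxyphenol); the temporary lactone ring closes first (steps 1–2); the arene is then filled position by position (CHO, free OH, allyl → prenyl); the pyranone closes last (step 9); the lactone is then opened.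
- Enabling feature: the pyranone C4 ketone sits on the benzene carbon flanked by two phenolic oxygens (O1 and the 5-OH) and carries the CHMe–CHMe–O1 unit, so the ring is a closed aryl 2-methylbut-2-enoyl ketone. With the 5-O locked in the lactone, only O1 can add to the β-carbon.
- Stereochemistry: the benzylic centre (R) comes from iminium catalysis in step 1; C2 (S) from the quinidine-catalysed oxa-Michael addition; C3 (R) from kinetic protonation of the resulting enol anti to the C2 methyl (cis).

Key step: step 9

Assumption: the catalyst antipodes named in steps 1 and 9 are those expected from the usual facial models; the mirror-image catalysts are equally available and would be used if a trial shows the opposite sense.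

**Step 1**
Reactants: 1 3,5-dimethoxyphenol; 2 (E)-oct-2-enal
Product: 4 (4R)-5,7-dimethoxy-4-pentylchroman-2-ol (anomeric mixture), via open-chain hydroxy aldehyde 3 (not isolated)
Conditions: (S)-α,α-diphenylprolinol TMS ether (20 mol %), PhCO2H (20 mol %), toluene, 0 °C → rt
Reagents that add atoms: none
Why: Iminium-catalysed Friedel–Crafts alkylation/hemiacetalisation cascade of an electron-rich phenol with an enal: the carbon ortho to the OH of 1 should add to C3 of the (E)-iminium ion of 2 on the face away from the CPh2OTMS group, which sets the benzylic centre as R, and the phenol OH then closes on the released aldehyde.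

**Step 2**
Reactants: 4 (4R)-5,7-dimethoxy-4-pentylchroman-2-ol
Product: 5 (4R)-5,7-dimethoxy-4-pentylchroman-2-one
Conditions: Dess–Martin periodinane (1.3 equiv), CH2Cl2, rt
Reagents that add atoms: none
Why: Dess–Martin oxidation of a lactol to the lactone, which is the temporary ring that later masks the acid and the future 5-OH; the benzylic centre is not enolisable and is untouched.

**Step 3**
Reactants: 5 (4R)-5,7-dimethoxy-4-pentylchroman-2-one
Product: 6 (4R)-5,7-dimethoxy-2-oxo-4-pentylchromane-8-carbaldehyde
Conditions: Cl2CHOMe, TiCl4, CH2Cl2, −78 → 0 °C; then H2O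
Reagents that add atoms: dichloromethyl methyl ether, ClC(Cl)OC (formyl carbon); water, O (formyl oxygen, on hydrolysis)
Why: Rieche formylation of an activated arene: C8 is para to the 5-OMe and ortho to the 7-OMe and is flanked on its other side only by the ring oxygen, so it should be preferred to C6, which lies between two methoxy groups (the same preference as in the formylation of 3,5-dimethoxytoluene next to the methyl group).

**Step 4**
Reactants: 6 (4R)-5,7-dimethoxy-2-oxo-4-pentylchromane-8-carbaldehyde
Product: 7 (4R)-7-hydroxy-5-methoxy-2-oxo-4-pentylchromane-8-carbaldehyde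
Conditions: BCl3 (1.3 equiv), CH2Cl2, −78 → 0 °C; then H2O
Reagents that add atoms: none
Why: Chelation-controlled Lewis-acid demethylation: BCl3 bridges the aldehyde oxygen and the ortho 7-OMe oxygen in a six-membered chelate and chloride removes only that methyl, while the para 5-OMe and the lactone should remain.

**Step 5**
Reactants: 7 (4R)-7-hydroxy-5-methoxy-2-oxo-4-pentylchromane-8-carbaldehyde
Product: 8 (4R)-7-(allyloxy)-5-methoxy-2-oxo-4-pentylchromane-8-carbaldehyde
Conditions: allyl bromide, K2CO3, DMF, rt
Reagents that add atoms: allyl bromide, C=CCBr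
Why: Williamson O-alkylation of the single free (aldehyde-chelated) phenol under mild carbonate conditions that the aryl lactone should tolerate.

**Step 6**
Reactants: 8 (4R)-7-(allyloxy)-5-methoxy-2-oxo-4-pentylchromane-8-carbaldehyde
Product: 9 (4R)-6-allyl-7-hydroxy-5-methoxy-2-oxo-4-pentylchromane-8-carbaldehyde
Conditions: N,N-diethylaniline, 190 °C, sealed tube
Reagents that add atoms: none
Why: Aromatic Claisen rearrangement: of the two positions ortho to O7, C8 carries the formyl group, so the [3,3] shift should deliver the allyl group to C6 only, and tautomerisation restores the chelated phenol.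

**Step 7**
Reactants: 9 (4R)-6-allyl-7-hydroxy-5-methoxy-2-oxo-4-pentylchromane-8-carbaldehyde
Product: 10 (4R)-7-hydroxy-5-methoxy-6-(3-methylbut-2-en-1-yl)-2-oxo-4-pentylchromane-8-carbaldehyde
Conditions: 2-methyl-2-butene (excess), Grubbs II catalyst (5 mol %), 1,4-benzoquinone (10 mol %), CH2Cl2, 40 °C
Reagents that add atoms: 2-methyl-2-butene, CC=C(C)C
Why: Olefin cross-metathesis of the terminal allyl group with excess 2-methyl-2-butene gives the prenyl group with loss of propene; benzoquinone suppresses Ru–H isomerisation to the propenylarene, and the prenyl group is made only now because the Lewis-acid steps 3 and 4 would cyclise an ortho-prenylphenol.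

**Step 8**
Reactants: 10 (4R)-7-hydroxy-5-methoxy-6-(3-methylbut-2-en-1-yl)-2-oxo-4-pentylchromane-8-carbaldehyde; 11 but-2-yne
Product: 12 (4R)-7-hydroxy-5-methoxy-8-[(2E)-2-methylbut-2-enoyl]-6-(3-methylbut-2-en-1-yl)-4-pentylchroman-2-one
Conditions: [RhCl(cod)]2 (2.5 mol %), dppf (5 mol %), Na2CO3 (10 mol %), but-2-yne (5 equiv), toluene, 90 °C, sealed tube
Reagents that add atoms: none
Why: Rh(I)-catalysed intermolecular alkyne hydroacylation by a salicylaldehyde: the ortho phenoxide chelates the acyl–Rh–H intermediate and so suppresses decarbonylation, and syn addition of acyl and H across but-2-yne gives the (E)-2-methylbut-2-enoyl (tigloyl) ketone, the trisubstituted prenyl alkene being too hindered to insert.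

**Step 9**
Reactants: 12 (4R)-7-hydroxy-5-methoxy-8-[(2E)-2-methylbut-2-enoyl]-6-(3-methylbut-2-en-1-yl)-4-pentylchroman-2-one
Product: 14 (4R,8S,9R)-5-methoxy-8,9-dimethyl-6-(3-methylbut-2-en-1-yl)-4-pentyl-3,4,8,9-tetrahydro-2H,10H-pyrano[2,3-f]chromene-2,10-dione, via ring enol 13 (not isolated)
Conditions: quinidine (20 mol %), PhCl, 15 °C
Reagents that add atoms: none
Why: The closest known reaction type is the cinchona-alkaloid-catalysed enantioselective intramolecular oxa-Michael addition of o-tigloylphenols to cis-2,3-dimethylchroman-4-ones. The quinuclidine nitrogen of quinidine takes up the proton of the 7-OH (acidified by its hydrogen bond to the enone C=O) while the C9-OH holds the carbonyl oxygen, and the phenoxide oxygen adds to the β-carbon of the (E)-enone to give the ring enol 13. The pyranone closes in the 6-endo-trig mode by formation of the O7–C8 bond (O1–C2 of the target). C8 (S) is set by the catalyst, quinidine being chosen as the pseudoenantiomer of quinine, which is known to give the opposite (R)-configured cis series in this substrate class; C9 (R) is set by kinetic protonation of enol 13 by the quinuclidinium ion on the face anti to the new C8 methyl, which places the two methyl groups cis. The regioselectivity needed is that only one of the two oxygens ortho to the acyl group adds, and this is secured by the lactone, which holds the other oxygen as an aryl ester; the C4 centre is remote and should not override the catalyst. The cis isomer is the kinetic product, so a non-polar solvent, a low temperature and a stop at full conversion are used to avoid amine-mediated equilibration to trans.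

**Step 10**
Reactants: 14 (4R,8S,9R)-5-methoxy-8,9-dimethyl-6-(3-methylbut-2-en-1-yl)-4-pentyl-3,4,8,9-tetrahydro-2H,10H-pyrano[2,3-f]chromene-2,10-dione
Product: 15 (3R)-3-[(2S,3R)-5-hydroxy-7-methoxy-2,3-dimethyl-8-(3-methylbut-2-en-1-yl)-4-oxochroman-6-yl]octanoic acid (target)
Conditions: LiOH·H2O (1.05 equiv), THF–H2O 3:1, 0 °C; then 1 M HCl to pH 3–4, 0 °C
Reagents that add atoms: lithium hydroxide, [Li+].[OH-] (its oxygen ends in the carboxyl group)
Why: Saponification of the aryl ester (lactone) by one equivalent of hydroxide, which should be far faster than enolisation of the ketone; the base is consumed as the carboxylate and the released phenol is hydrogen-bonded to the C4 ketone, so that neither C3 epimerisation nor retro-oxa-Michael opening is expected, and cold acidification to pH 3–4 gives the hydroxy acid without relactonisation.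

**Compound list**
1 | 3,5-dimethoxyphenol | COc1cc(O)cc(OC)c1 | starting material
2 | (E)-oct-2-enal | CCCCC/C=C/C=O | starting material
3 | (3R)-3-(2-hydroxy-4,6-dimethoxyphenyl)octanal | CCCCC[C@H](CC=O)c1c(O)cc(OC)cc1OC | intermediate (not isolated)
4 | (4R)-5,7-dimethoxy-4-pentylchroman-2-ol (anomeric mixture) | CCCCC[C@@H]1CC(O)Oc2cc(OC)cc(OC)c21 | intermediate
5 | (4R)-5,7-dimethoxy-4-pentylchroman-2-one | CCCCC[C@@H]1CC(=O)Oc2cc(OC)cc(OC)c21 | intermediate
6 | (4R)-5,7-dimethoxy-2-oxo-4-pentylchromane-8-carbaldehyde | CCCCC[C@@H]1CC(=O)Oc2c(C=O)c(OC)cc(OC)c21 | intermediate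
7 | (4R)-7-hydroxy-5-methoxy-2-oxo-4-pentylchromane-8-carbaldehyde | CCCCC[C@@H]1CC(=O)Oc2c(C=O)c(O)cc(OC)c21 | intermediate
8 | (4R)-7-(allyloxy)-5-methoxy-2-oxo-4-pentylchromane-8-carbaldehyde | CCCCC[C@@H]1CC(=O)Oc2c(C=O)c(OCC=C)cc(OC)c21 | intermediate
9 | (4R)-6-allyl-7-hydroxy-5-methoxy-2-oxo-4-pentylchromane-8-carbaldehyde | CCCCC[C@@H]1CC(=O)Oc2c(C=O)c(O)c(CC=C)c(OC)c21 | intermediate
10 | (4R)-7-hydroxy-5-methoxy-6-(3-methylbut-2-en-1-yl)-2-oxo-4-pentylchromane-8-carbaldehyde | CCCCC[C@@H]1CC(=O)Oc2c(C=O)c(O)c(CC=C(C)C)c(OC)c21 | intermediate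
11 | but-2-yne | CC#CC | starting material
12 | (4R)-7-hydroxy-5-methoxy-8-[(2E)-2-methylbut-2-enoyl]-6-(3-methylbut-2-en-1-yl)-4-pentylchroman-2-one | CCCCC[C@@H]1CC(=O)Oc2c(C(=O)/C(C)=C/C)c(O)c(CC=C(C)C)c(OC)c21 | intermediate
13 | (4R,8S)-10-hydroxy-5-methoxy-8,9-dimethyl-6-(3-methylbut-2-en-1-yl)-4-pentyl-3,4-dihydro-2H,8H-pyrano[2,3-f]chromen-2-one (ring enol) | CCCCC[C@@H]1CC(=O)Oc2c3C(O)=C(C)[C@H](C)Oc3c(CC=C(C)C)c(OC)c21 | intermediate (not isolated)
14 | (4R,8S,9R)-5-methoxy-8,9-dimethyl-6-(3-methylbut-2-en-1-yl)-4-pentyl-3,4,8,9-tetrahydro-2H,10H-pyrano[2,3-f]chromene-2,10-dione | CCCCC[C@@H]1CC(=O)Oc2c3C(=O)[C@H](C)[C@H](C)Oc3c(CC=C(C)C)c(OC)c21 | intermediate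
15 | (3R)-3-[(2S,3R)-5-hydroxy-7-methoxy-2,3-dimethyl-8-(3-methylbut-2-en-1-yl)-4-oxochroman-6-yl]octanoic acid | CCCCC[C@H](CC(=O)O)c1c(O)c2c(c(CC=C(C)C)c1OC)O[C@@H](C)[C@@H](C)C2=O | target

**Count**
Total steps: 10. Longest linear sequence: 10 steps (1 → 15); but-2-yne (11) joins at step 8.

**Steps most likely to fail**

Step 9. The process at risk is facial discrimination in the C–O bond formation (pseudoenantiomeric catalyst, crowding by the ortho prenyl group); the kinetic cis relationship may also erode by enolisation, and the aryl lactone may slowly acylate the catalyst hydroxyl. The fallback sets out from 12 and returns to 14; it closes the ring by SN2 displacement at a carbinol centre instead of by conjugate addition. Copper(I)-catalysed enantioselective conjugate borylation of 12 (CuCl, NaOt-Bu, Josiphos-type ligand of the antipode that gives the 3R boronate, B2pin2, MeOH, THF, −20 °C, where the borylation should outrun background cyclisation) would give the β-boryl ketone F1. Buffered oxidation (H2O2, pH 7 phosphate, THF, 0 °C, retention at carbon) would give the β-hydroxy ketone F2. Mitsunobu closure (PPh3, DIAD, toluene, 0 °C) lets the phenol oxygen displace the activated carbinol with inversion, which fixes C8 as S independently of any oxa-Michael face selectivity. It should return 14 together with its C9 epimer, the trans-chromanone F3, from which 14 is separated by chromatography.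

Step 8. The process at risk is slow C–H activation or decarbonylation at the doubly ortho-substituted aldehyde, or premature base-mediated (racemic) ring closure of the product at 90 °C. The fallback sets out from 10 and returns to 12. Nozaki–Hiyama–Kishi addition of (E)-2-bromobut-2-ene (CrCl2, cat. NiCl2, DMF, rt), which should tolerate the lactone and the phenol, would give the allylic alcohol F4. MnO2 (CH2Cl2, rt) would then oxidise this benzylic and allylic alcohol to 12 under neutral conditions.

Step 3. The process at risk is incomplete regiocontrol, with attack at C6 between the two methoxy groups. The fallback sets out from 5 and returns to 6; it uses the lactone oxygen as an ortho director. Methanolysis (cat. K2CO3, MeOH, rt) would open 5 to the phenol ester F5, whose only free ortho position is the future C8. Magnesium-mediated ortho-formylation (MgCl2, Et3N, paraformaldehyde, MeCN, reflux), which is specific for the position ortho to the phenoxide, would give the salicylaldehyde ester F6. p-TsOH (cat.) in toluene at reflux would reclose the lactone with loss of methanol to give 6.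

**Further compounds**
F1 | step 9 | (4R)-7-hydroxy-5-methoxy-8-[(3R)-2-methyl-3-(4,4,5,5-tetramethyl-1,3,2-dioxaborolan-2-yl)butanoyl]-6-(3-methylbut-2-en-1-yl)-4-pentylchroman-2-one (C2′ epimers) | CCCCC[C@@H]1CC(=O)Oc2c(C(=O)C(C)[C@@H](C)B3OC(C)(C)C(C)(C)O3)c(O)c(CC=C(C)C)c(OC)c21
F2 | step 9 | (4R)-7-hydroxy-8-[(3R)-3-hydroxy-2-methylbutanoyl]-5-methoxy-6-(3-methylbut-2-en-1-yl)-4-pentylchroman-2-one (C2′ epimers) | CCCCC[C@@H]1CC(=O)Oc2c(C(=O)C(C)[C@@H](C)O)c(O)c(CC=C(C)C)c(OC)c21
F3 | step 9 | (4R,8S,9S)-5-methoxy-8,9-dimethyl-6-(3-methylbut-2-en-1-yl)-4-pentyl-3,4,8,9-tetrahydro-2H,10H-pyrano[2,3-f]chromene-2,10-dione | CCCCC[C@@H]1CC(=O)Oc2c3C(=O)[C@@H](C)[C@H](C)Oc3c(CC=C(C)C)c(OC)c21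
F4 | step 8 | (4R)-7-hydroxy-8-[(2E)-1-hydroxy-2-methylbut-2-en-1-yl]-5-methoxy-6-(3-methylbut-2-en-1-yl)-4-pentylchroman-2-one (carbinol epimers) | CCCCC[C@@H]1CC(=O)Oc2c(C(O)/C(C)=C/C)c(O)c(CC=C(C)C)c(OC)c21
F5 | step 3 | methyl (3R)-3-(2-hydroxy-4,6-dimethoxyphenyl)octanoate | CCCCC[C@H](CC(=O)OC)c1c(O)cc(OC)cc1OC
F6 | step 3 | methyl (3R)-3-(3-formyl-2-hydroxy-4,6-dimethoxyphenyl)octanoate | CCCCC[C@H](CC(=O)OC)c1c(O)c(C=O)c(OC)cc1OC
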